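**Retrosynthetic overview**

- The C2–aryl bond and the C2 stereocentre are made in the penultimate step by an enantioselective Pd-catalysed decarboxylative conjugate arylation of a 6-lavandulyl chromone with 2,4,6-tris(methoxymethoxy)benzoic acid (ring B); global MOM removal follows.
- The pyranone (ring C) is the only ring built. It is closed as a chromone from an o-hydroxyacetophenone whose single free OH lies para to the lavandulyl group, which fixes substitution at C6.
- The aryl–CH2 bond comes from a Negishi coupling of (S)-lavandulylzinc iodide with a 4-iodo-3,5-bis(MOM-oxy)phenyl boronate; the boronate is then oxidised to the ring-closing phenol.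
- Both phloroglucinol rings come from resorcinol: the third oxygen by Ir-catalysed C–H borylation and oxidation, the iodide and the carboxyl group by directed ortho-lithiation.
- The lavandulyl stereocentre comes from an enantioselective α-prenylation of 3-methylbut-3-enoic acid, then reduction and iodination.

Assumption: the (R,R)-tetramine in step 4 and (R)-t-BuPyOx in step 14 are taken to give the configurations drawn, by analogy with the known sense of induction of the parent reactions; if either sense is reversed, the mirror-image reagent or ligand is used.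

**Route**

Step 1
Reactants: 1 resorcinol (benzene-1,3-diol)
Product: 2 1,3-bis(methoxymethoxy)benzene
Conditions: MOMCl (2.5 equiv), i-Pr2NEt (3 equiv), CH2Cl2, 0 °C → rt
Reagents that add atoms: chloromethyl methyl ether, COCCl
Why: Double O-alkylation of the phenols (Williamson-type acetal protection) gives the bis-MOM ether, whose oxygens later direct ortho-lithiation and survive the organometallic steps.

Step 2
Reactants: 2 1,3-bis(methoxymethoxy)benzene
Product: 4 2-iodo-1,3-bis(methoxymethoxy)benzene, via aryllithium 3 (not isolated)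
Conditions: n-BuLi (1.1 equiv), THF, 0 °C, 1 h; then I2, −78 °C → rt
Reagents that add atoms: iodine, II
Why: Directed ortho-metalation, in which the C2–H flanked by both MOM ethers is the most acidic and best coordinated site, followed by trapping of the aryllithium with iodine.

Step 3
Reactants: 4 2-iodo-1,3-bis(methoxymethoxy)benzene
Product: 5 2-[4-iodo-3,5-bis(methoxymethoxy)phenyl]-4,4,5,5-tetramethyl-1,3,2-dioxaborolane
Conditions: [Ir(OMe)(cod)]2 (1.5 mol%; cod = 1,5-cyclooctadiene), 4,4'-di-tert-butyl-2,2'-bipyridine (3 mol%), B2pin2 (0.55 equiv), THF, 80 °C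
Reagents that add atoms: bis(pinacolato)diboron, CC1(C)OB(OC1(C)C)B1OC(C)(C)C(C)(C)O1
Why: Iridium-catalysed aromatic C–H borylation is sterically controlled, so only the C–H with no ortho substituent (para to iodine) reacts, and aryl iodides are tolerated.

Step 4
Reactants: 6 3-methylbut-3-enoic acid; 7 prenyl bromide (1-bromo-3-methylbut-2-ene)
Product: 9 (2S)-5-methyl-2-(prop-1-en-2-yl)hex-4-enoic acid, via dilithium dienediolate 8 (not isolated)
Conditions: (R,R)-N1,N3-bis[1-phenyl-2-(piperidin-1-yl)ethyl]propane-1,3-diamine (1.05 equiv), n-BuLi (4.1 equiv), THF, 0 °C; then 6, −78 → 0 °C; then 7, −78 °C; 1 M HCl work-up (tetramine recovered by acid–base extraction)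
Reagents that add atoms: none
Why: Enantioselective enolate alkylation in which the lithium dienediolate of the β,γ-unsaturated acid sits in a mixed aggregate with the chiral dilithium amide (a noncovalent, recoverable auxiliary), so that the α-carbon attacks the primary allylic bromide by SN2 on one face and sets the (S) centre.

Step 5
Reactants: 9 (2S)-5-methyl-2-(prop-1-en-2-yl)hex-4-enoic acid
Product: 10 (2S)-5-methyl-2-(prop-1-en-2-yl)hex-4-en-1-ol ((S)-lavandulol)
Conditions: LiAlH4 (1.5 equiv), Et2O, 0 °C → rt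
Reagents that add atoms: none
Why: Hydride reduction of the carboxylic acid with LiAlH4, in which the carboxylate is not enolised and the isolated alkenes are inert, so the stereocentre and both double bonds are kept.

Step 6
Reactants: 10 (2S)-5-methyl-2-(prop-1-en-2-yl)hex-4-en-1-ol
Product: 11 (3S)-3-(iodomethyl)-2,6-dimethylhepta-1,5-diene ((S)-lavandulyl iodide)
Conditions: PPh3 (1.2 equiv), I2 (1.2 equiv), imidazole (1.5 equiv), CH2Cl2, 0 °C
Reagents that add atoms: iodine, II
Why: Appel-type iodination, in which the alkoxyphosphonium ion is displaced by iodide in an SN2 reaction at the primary carbon, leaving the adjacent stereocentre untouched.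

Step 7
Reactants: 11 (3S)-3-(iodomethyl)-2,6-dimethylhepta-1,5-diene; 5 2-[4-iodo-3,5-bis(methoxymethoxy)phenyl]-4,4,5,5-tetramethyl-1,3,2-dioxaborolane
Product: 14 3,5-bis(methoxymethoxy)-4-[(2R)-5-methyl-2-(prop-1-en-2-yl)hex-4-en-1-yl]phenol, via alkylzinc iodide 12 (not isolated), via coupled aryl boronate 13 (not isolated)
Conditions: 11 (1.3 equiv), Zn dust (2 equiv; activated by BrCH2CH2Br, Me3SiCl), LiCl, THF, 40 °C; then 5, Pd(OAc)2 (2 mol%), SPhos (4 mol%), THF, 40 °C; then 3 M NaOH, 30% H2O2, 0 °C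
Reagents that add atoms: hydrogen peroxide, OO
Why: Negishi sp3–sp2 cross-coupling of a primary alkylzinc (stereocentre β to zinc, configurationally inert) with the aryl iodide, the pinacol boronate being unreactive without base, followed by oxidation of the C–B bond to the phenol by alkaline peroxide.

Step 8
Reactants: 14 3,5-bis(methoxymethoxy)-4-[(2R)-5-methyl-2-(prop-1-en-2-yl)hex-4-en-1-yl]phenol
Product: 15 2-iodo-3,5-bis(methoxymethoxy)-4-[(2R)-5-methyl-2-(prop-1-en-2-yl)hex-4-en-1-yl]phenol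
Conditions: NIS (1.0 equiv), CH2Cl2, −40 → −20 °C
Reagents that add atoms: N-iodosuccinimide, O=C1CCC(=O)N1I
Why: Electrophilic aromatic iodination of a highly activated phenol, where the two remaining ring positions are equivalent (both ortho to OH) and the arene outcompetes the alkenes for the iodonium source at low temperature.

Step 9
Reactants: 15 2-iodo-3,5-bis(methoxymethoxy)-4-[(2R)-5-methyl-2-(prop-1-en-2-yl)hex-4-en-1-yl]phenol
Product: 17 1-{6-hydroxy-2,4-bis(methoxymethoxy)-3-[(2R)-5-methyl-2-(prop-1-en-2-yl)hex-4-en-1-yl]phenyl}ethan-1-one, via dilithiated phenoxide 16 (not isolated)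
Conditions: n-BuLi (2.2 equiv), THF, −78 °C; then MeC(O)N(OMe)Me (1.5 equiv), −78 → 0 °C; aq. NH4Cl
Reagents that add atoms: N-methoxy-N-methylacetamide, CC(=O)N(C)OC
Why: Deprotonation of the phenol followed by iodine–lithium exchange gives an ortho-lithiated phenoxide, which is acylated by the Weinreb amide through a stable chelated tetrahedral intermediate that prevents over-addition.

Step 10
Reactants: 17 1-{6-hydroxy-2,4-bis(methoxymethoxy)-3-[(2R)-5-methyl-2-(prop-1-en-2-yl)hex-4-en-1-yl]phenyl}ethan-1-one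
Product: 19 5,7-bis(methoxymethoxy)-6-[(2R)-5-methyl-2-(prop-1-en-2-yl)hex-4-en-1-yl]-4H-chromen-4-one, via enaminone 18 (not isolated)
Conditions: Me2NCH(OMe)2 (3 equiv), toluene, 95 °C; concentrate; then AcOH, CH2Cl2, 40 °C
Reagents that add atoms: N,N-dimethylformamide dimethyl acetal, COC(OC)N(C)C
Why: Condensation of the methyl ketone with the amide acetal gives an enaminone, and acid-promoted 6-endo oxa-Michael addition of the only free phenol with loss of dimethylamine closes the pyranone ring (enaminone route to chromones), which places the lavandulyl group at C6.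

Step 11
Reactants: 2 1,3-bis(methoxymethoxy)benzene
Product: 21 3,5-bis(methoxymethoxy)phenol, via aryl boronate 20 (not isolated)
Conditions: [Ir(OMe)(cod)]2 (1.5 mol%), 4,4'-di-tert-butyl-2,2'-bipyridine (3 mol%), B2pin2 (0.55 equiv), THF, 80 °C; then 3 M NaOH, 30% H2O2, 0 °C
Reagents that add atoms: hydrogen peroxide, OO
Why: Sterically controlled iridium-catalysed C–H borylation at C5 (the only C–H without an ortho substituent), followed by oxidation of the boronate in the same flask, gives the phloroglucinol-type phenol.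

Step 12
Reactants: 21 3,5-bis(methoxymethoxy)phenol
Product: 22 1,3,5-tris(methoxymethoxy)benzene
Conditions: MOMCl (1.3 equiv), i-Pr2NEt (1.5 equiv), CH2Cl2, 0 °C → rt
Reagents that add atoms: chloromethyl methyl ether, COCCl
Why: O-Alkylation of the remaining phenol (acetal protection) gives a C3-symmetric arene in which all three C–H bonds are equivalent.

Step 13
Reactants: 22 1,3,5-tris(methoxymethoxy)benzene
Product: 24 2,4,6-tris(methoxymethoxy)benzoic acid, via aryllithium 23 (not isolated)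
Conditions: n-BuLi (1.1 equiv), THF, 0 °C, 1 h; then dry CO2 (gas), −78 → 0 °C; cold 1 M HCl to pH 3–4, extracted at once into EtOAc
Reagents that add atoms: carbon dioxide, O=C=O
Why: Directed ortho-metalation at one of the three equivalent C–H bonds, each flanked by two MOM ethers, followed by carboxylation of the aryllithium; brief cold acidification frees the acid without cleaving the MOM acetals.

Step 14
Reactants: 19 5,7-bis(methoxymethoxy)-6-[(2R)-5-methyl-2-(prop-1-en-2-yl)hex-4-en-1-yl]-4H-chromen-4-one; 24 2,4,6-tris(methoxymethoxy)benzoic acid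
Product: 25 (2S)-5,7-bis(methoxymethoxy)-6-[(2R)-5-methyl-2-(prop-1-en-2-yl)hex-4-en-1-yl]-2-[2,4,6-tris(methoxymethoxy)phenyl]-2,3-dihydro-4H-chromen-4-one
Conditions: Pd(OCOCF3)2 (10 mol%), (R)-t-BuPyOx [(4R)-4-tert-butyl-2-(pyridin-2-yl)-4,5-dihydro-1,3-oxazole] (12 mol%), NH4PF6 (30 mol%), H2O (5 equiv), 24 (1.8 equiv, added in portions over 6 h), ClCH2CH2Cl, 60 °C, 24 h
Reagents that add atoms: none
Why: Proposed new method: an enantioselective decarboxylative conjugate arylation of a chromone, in which the cationic divalent palladium complex of (R)-t-BuPyOx exchanges trifluoroacetate for the carboxylate of 24, the electron-rich, doubly ortho-alkoxylated carboxylate loses CO2 by ipso-palladation to give an aryl–palladium species, this inserts the C2=C3 bond of 19 on the face selected by the tert-butyl group of the ligand to set C2 as S, and the palladium enolate is protonated by the next molecule of 24 (or water), which regenerates the palladium carboxylate so that no oxidant, base or organoboron reagent is needed; the closest known reaction type is the Pd/PyOx-catalysed asymmetric conjugate addition of arylboronic acids to chromones, with transmetalation replaced by the decarboxylative palladation of 2,6-dialkoxybenzoic acids known from decarboxylative Heck reactions.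

Step 15
Reactants: 25 (2S)-5,7-bis(methoxymethoxy)-6-[(2R)-5-methyl-2-(prop-1-en-2-yl)hex-4-en-1-yl]-2-[2,4,6-tris(methoxymethoxy)phenyl]-2,3-dihydro-4H-chromen-4-one
Product: 27 (2S)-5,7-dihydroxy-6-[(2R)-5-methyl-2-(prop-1-en-2-yl)hex-4-en-1-yl]-2-(2,4,6-trihydroxyphenyl)-2,3-dihydro-4H-chromen-4-one, via pentakis(trimethylsilyl) ether 26 (not isolated)
Conditions: Me3SiOTf (10 equiv), 2,2'-bipyridyl (15 equiv), MeCN, 0 °C → rt; then H2O, rt
Reagents that add atoms: none
Why: The five aryl MOM ethers are exchanged to aryl silyl ethers by the silyl triflate buffered with 2,2'-bipyridyl and then hydrolysed by water, an acetal cleavage without free Brønsted acid or base that spares the alkenes and avoids chalcone ring-opening at the labile C2 centre.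

**Compound list**

1 | resorcinol (benzene-1,3-diol) | Oc1cccc(O)c1 | starting material
2 | 1,3-bis(methoxymethoxy)benzene | COCOc1cccc(OCOC)c1 | intermediate
3 | 2,6-bis(methoxymethoxy)phenyllithium | [Li]c1c(OCOC)cccc1OCOC | intermediate
4 | 2-iodo-1,3-bis(methoxymethoxy)benzene | COCOc1cccc(OCOC)c1I | intermediate
5 | 2-[4-iodo-3,5-bis(methoxymethoxy)phenyl]-4,4,5,5-tetramethyl-1,3,2-dioxaborolane | COCOc1cc(B2OC(C)(C)C(C)(C)O2)cc(OCOC)c1I | intermediate
6 | 3-methylbut-3-enoic acid | C=C(C)CC(=O)O | starting material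
7 | prenyl bromide (1-bromo-3-methylbut-2-ene) | CC(C)=CCBr | starting material
8 | dilithium dienediolate of 3-methylbut-3-enoic acid | C=C(C)C=C(O[Li])O[Li] | intermediate
9 | (2S)-5-methyl-2-(prop-1-en-2-yl)hex-4-enoic acid | C=C(C)[C@H](CC=C(C)C)C(=O)O | intermediate
10 | (2S)-5-methyl-2-(prop-1-en-2-yl)hex-4-en-1-ol | C=C(C)[C@H](CC=C(C)C)CO | intermediate
11 | (3S)-3-(iodomethyl)-2,6-dimethylhepta-1,5-diene | C=C(C)[C@H](CC=C(C)C)CI | intermediate
12 | [(2S)-5-methyl-2-(prop-1-en-2-yl)hex-4-en-1-yl]zinc iodide | C=C(C)[C@H](CC=C(C)C)C[Zn]I | intermediate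
13 | 2-{3,5-bis(methoxymethoxy)-4-[(2R)-5-methyl-2-(prop-1-en-2-yl)hex-4-en-1-yl]phenyl}-4,4,5,5-tetramethyl-1,3,2-dioxaborolane | C=C(C)[C@H](CC=C(C)C)Cc1c(OCOC)cc(B2OC(C)(C)C(C)(C)O2)cc1OCOC | intermediate
14 | 3,5-bis(methoxymethoxy)-4-[(2R)-5-methyl-2-(prop-1-en-2-yl)hex-4-en-1-yl]phenol | C=C(C)[C@H](CC=C(C)C)Cc1c(OCOC)cc(O)cc1OCOC | intermediate
15 | 2-iodo-3,5-bis(methoxymethoxy)-4-[(2R)-5-methyl-2-(prop-1-en-2-yl)hex-4-en-1-yl]phenol | C=C(C)[C@H](CC=C(C)C)Cc1c(OCOC)cc(O)c(I)c1OCOC | intermediate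
16 | lithium 2-lithio-3,5-bis(methoxymethoxy)-4-[(2R)-5-methyl-2-(prop-1-en-2-yl)hex-4-en-1-yl]phenoxide | C=C(C)[C@H](CC=C(C)C)Cc1c(OCOC)cc(O[Li])c([Li])c1OCOC | intermediate
17 | 1-{6-hydroxy-2,4-bis(methoxymethoxy)-3-[(2R)-5-methyl-2-(prop-1-en-2-yl)hex-4-en-1-yl]phenyl}ethan-1-one | C=C(C)[C@H](CC=C(C)C)Cc1c(OCOC)cc(O)c(C(C)=O)c1OCOC | intermediate
18 | (2E)-3-(dimethylamino)-1-{6-hydroxy-2,4-bis(methoxymethoxy)-3-[(2R)-5-methyl-2-(prop-1-en-2-yl)hex-4-en-1-yl]phenyl}prop-2-en-1-one | C=C(C)[C@H](CC=C(C)C)Cc1c(OCOC)cc(O)c(C(=O)/C=C/N(C)C)c1OCOC | intermediate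
19 | 5,7-bis(methoxymethoxy)-6-[(2R)-5-methyl-2-(prop-1-en-2-yl)hex-4-en-1-yl]-4H-chromen-4-one | C=C(C)[C@H](CC=C(C)C)Cc1c(OCOC)cc2occc(=O)c2c1OCOC | intermediate
20 | 2-[3,5-bis(methoxymethoxy)phenyl]-4,4,5,5-tetramethyl-1,3,2-dioxaborolane | COCOc1cc(OCOC)cc(B2OC(C)(C)C(C)(C)O2)c1 | intermediate
21 | 3,5-bis(methoxymethoxy)phenol | COCOc1cc(O)cc(OCOC)c1 | intermediate
22 | 1,3,5-tris(methoxymethoxy)benzene | COCOc1cc(OCOC)cc(OCOC)c1 | intermediate
23 | 2,4,6-tris(methoxymethoxy)phenyllithium | [Li]c1c(OCOC)cc(OCOC)cc1OCOC | intermediate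
24 | 2,4,6-tris(methoxymethoxy)benzoic acid | COCOc1cc(OCOC)c(C(=O)O)c(OCOC)c1 | intermediate
25 | (2S)-5,7-bis(methoxymethoxy)-6-[(2R)-5-methyl-2-(prop-1-en-2-yl)hex-4-en-1-yl]-2-[2,4,6-tris(methoxymethoxy)phenyl]-2,3-dihydro-4H-chromen-4-one | C=C(C)[C@H](CC=C(C)C)Cc1c(OCOC)cc2c(c1OCOC)C(=O)C[C@@H](c1c(OCOC)cc(OCOC)cc1OCOC)O2 | intermediate
26 | (2S)-6-[(2R)-5-methyl-2-(prop-1-en-2-yl)hex-4-en-1-yl]-5,7-bis(trimethylsilyloxy)-2-[2,4,6-tris(trimethylsilyloxy)phenyl]-2,3-dihydro-4H-chromen-4-one | C=C(C)[C@H](CC=C(C)C)Cc1c(O[Si](C)(C)C)cc2c(c1O[Si](C)(C)C)C(=O)C[C@@H](c1c(O[Si](C)(C)C)cc(O[Si](C)(C)C)cc1O[Si](C)(C)C)O2 | intermediate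
27 | (2S)-5,7-dihydroxy-6-[(2R)-5-methyl-2-(prop-1-en-2-yl)hex-4-en-1-yl]-2-(2,4,6-trihydroxyphenyl)-2,3-dihydro-4H-chromen-4-one | C=C(C)[C@H](CC=C(C)C)Cc1c(O)cc2c(c1O)C(=O)C[C@@H](c1c(O)cc(O)cc1O)O2 | target

**Step count and risks**

Total step count: 15.
Longest linear sequence: 9 steps (1, 2, 3, 7, 8, 9, 10, 14, 15; the line from 6 and 7 through steps 4, 5, 6 and then 7, 8, 9, 10, 14, 15 is equally long). The ring B branch (1, 11, 12, 13, 14, 15) has 6 steps.

Most likely to fail, step 14 (the proposed new step). The aryl–palladium species carries two ortho substituents at the insertion stage, and it can be protonated before insertion (protodecarboxylation back to 22). It could also insert the isopropenyl group of 19 in a Heck-type path, and acid 24 may slowly cleave MOM ethers at 60 °C. The fallback uses known chemistry, sets out from 17 and 22, and comes back to the route at 25. Compound 22 is lithiated as in step 13 to the aryllithium 23, which is quenched with DMF instead of CO2 (aq. NH4Cl work-up) to give 2,4,6-tris(methoxymethoxy)benzaldehyde F1. Claisen–Schmidt condensation of F1 with 17 (KOH, EtOH–H2O, rt) gives the 2'-hydroxychalcone (2E)-1-{6-hydroxy-2,4-bis(methoxymethoxy)-3-[(2R)-5-methyl-2-(prop-1-en-2-yl)hex-4-en-1-yl]phenyl}-3-[2,4,6-tris(methoxymethoxy)phenyl]prop-2-en-1-one F2. NaOAc in refluxing EtOH closes ring C by oxa-Michael addition to a near 1:1 mixture of 25 and its C2 epimer (2R)-5,7-bis(methoxymethoxy)-6-[(2R)-5-methyl-2-(prop-1-en-2-yl)hex-4-en-1-yl]-2-[2,4,6-tris(methoxymethoxy)phenyl]-2,3-dihydro-4H-chromen-4-one F3, because the lavandulyl centre is too remote to bias the closure. The two are separated by preparative HPLC on an amylose tris(3,5-dimethylphenylcarbamate) phase, and F3 is returned to the mixture by renewed NaOAc treatment through F2.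

Second, step 7. The aryl iodide is flanked by two MOM ethers, the alkylzinc is β-branched and homoallylic, and the oxidation is run on the crude coupling mixture. The fallback replaces the cross-coupling by a carbonyl addition and radical deoxygenation; it sets out from 21 and 10 and comes back at 14. Compound 21 is silylated (i-Pr3SiCl, imidazole, DMF) to [3,5-bis(methoxymethoxy)phenoxy]tri(propan-2-yl)silane F4. Compound 10 is oxidised (Dess–Martin periodinane, NaHCO3, CH2Cl2, 0 °C) to (2S)-5-methyl-2-(prop-1-en-2-yl)hex-4-enal F5, which is used at once because its α-centre epimerises easily. F4 is lithiated between its two MOM ethers (n-BuLi, THF, 0 °C) to 2,6-bis(methoxymethoxy)-4-[tri(propan-2-yl)silyloxy]phenyllithium F6, which adds to F5 at −78 °C to give (2S)-1-{2,6-bis(methoxymethoxy)-4-[tri(propan-2-yl)silyloxy]phenyl}-5-methyl-2-(prop-1-en-2-yl)hex-4-en-1-ol F7 as a mixture of carbinol epimers. NaH, CS2 and MeI convert F7 into the xanthate O-[(2S)-1-{2,6-bis(methoxymethoxy)-4-[tri(propan-2-yl)silyloxy]phenyl}-5-methyl-2-(prop-1-en-2-yl)hex-4-en-1-yl] S-methyl dithiocarbonate F8. Barton–McCombie deoxygenation (Bu3SnH, AIBN, toluene, 80 °C; the benzylic radical does not rearrange) gives {3,5-bis(methoxymethoxy)-4-[(2R)-5-methyl-2-(prop-1-en-2-yl)hex-4-en-1-yl]phenoxy}tri(propan-2-yl)silane F9, and Bu4NF (THF, 0 °C) releases 14.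

Third, step 4. The enantiomeric excess and the α/γ selectivity of the noncovalent-auxiliary alkylation are unproven for this dienediolate and prenyl bromide. The fallback uses a covalent auxiliary; it sets out from 7 and comes back at 10. Commercial (4S)-4-benzyl-1,3-oxazolidin-2-one is deprotonated (n-BuLi, THF, −78 °C) to lithium (4S)-4-benzyl-2-oxo-1,3-oxazolidin-3-ide F10 and acylated with 3-methylbut-2-enoyl chloride to (4S)-4-benzyl-3-(3-methylbut-2-enoyl)-1,3-oxazolidin-2-one F11. NaN(SiMe3)2 (THF, −78 °C) removes a γ-proton to give the sodium (Z)-dienolate of (4S)-4-benzyl-3-(3-methylbut-2-enoyl)-1,3-oxazolidin-2-one F12, which is alkylated by 7 at the α-carbon on the face opposite the benzyl group to give (4S)-4-benzyl-3-[(2S)-5-methyl-2-(prop-1-en-2-yl)hex-4-enoyl]-1,3-oxazolidin-2-one F13. LiBH4 (Et2O, 1 equiv H2O, 0 °C) cleaves the auxiliary reductively and delivers 10.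

**Further compounds**

F1 | step 14 | 2,4,6-tris(methoxymethoxy)benzaldehyde | COCOc1cc(OCOC)c(C=O)c(OCOC)c1
F2 | step 14 | (2E)-1-{6-hydroxy-2,4-bis(methoxymethoxy)-3-[(2R)-5-methyl-2-(prop-1-en-2-yl)hex-4-en-1-yl]phenyl}-3-[2,4,6-tris(methoxymethoxy)phenyl]prop-2-en-1-one | C=C(C)[C@H](CC=C(C)C)Cc1c(OCOC)cc(O)c(C(=O)/C=C/c2c(OCOC)cc(OCOC)cc2OCOC)c1OCOC
F3 | step 14 | (2R)-5,7-bis(methoxymethoxy)-6-[(2R)-5-methyl-2-(prop-1-en-2-yl)hex-4-en-1-yl]-2-[2,4,6-tris(methoxymethoxy)phenyl]-2,3-dihydro-4H-chromen-4-one | C=C(C)[C@H](CC=C(C)C)Cc1c(OCOC)cc2c(c1OCOC)C(=O)C[C@H](c1c(OCOC)cc(OCOC)cc1OCOC)O2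
F4 | step 7 | [3,5-bis(methoxymethoxy)phenoxy]tri(propan-2-yl)silane | COCOc1cc(OCOC)cc(O[Si](C(C)C)(C(C)C)C(C)C)c1
F5 | step 7 | (2S)-5-methyl-2-(prop-1-en-2-yl)hex-4-enal | C=C(C)[C@H](CC=C(C)C)C=O
F6 | step 7 | 2,6-bis(methoxymethoxy)-4-[tri(propan-2-yl)silyloxy]phenyllithium | [Li]c1c(OCOC)cc(O[Si](C(C)C)(C(C)C)C(C)C)cc1OCOC
F7 | step 7 | (2S)-1-{2,6-bis(methoxymethoxy)-4-[tri(propan-2-yl)silyloxy]phenyl}-5-methyl-2-(prop-1-en-2-yl)hex-4-en-1-ol (both C1 epimers) | C=C(C)[C@H](CC=C(C)C)C(O)c1c(OCOC)cc(O[Si](C(C)C)(C(C)C)C(C)C)cc1OCOC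
F8 | step 7 | O-[(2S)-1-{2,6-bis(methoxymethoxy)-4-[tri(propan-2-yl)silyloxy]phenyl}-5-methyl-2-(prop-1-en-2-yl)hex-4-en-1-yl] S-methyl dithiocarbonate | C=C(C)[C@H](CC=C(C)C)C(OC(=S)SC)c1c(OCOC)cc(O[Si](C(C)C)(C(C)C)C(C)C)cc1OCOC
F9 | step 7 | {3,5-bis(methoxymethoxy)-4-[(2R)-5-methyl-2-(prop-1-en-2-yl)hex-4-en-1-yl]phenoxy}tri(propan-2-yl)silane | C=C(C)[C@H](CC=C(C)C)Cc1c(OCOC)cc(O[Si](C(C)C)(C(C)C)C(C)C)cc1OCOC
F10 | step 4 | lithium (4S)-4-benzyl-2-oxo-1,3-oxazolidin-3-ide | [Li]N1C(=O)OC[C@@H]1Cc1ccccc1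
F11 | step 4 | (4S)-4-benzyl-3-(3-methylbut-2-enoyl)-1,3-oxazolidin-2-one | CC(C)=CC(=O)N1C(=O)OC[C@@H]1Cc1ccccc1
F12 | step 4 | sodium (Z)-dienolate of (4S)-4-benzyl-3-(3-methylbut-2-enoyl)-1,3-oxazolidin-2-one | C=C(C)/C=C(\O[Na])N1C(=O)OC[C@@H]1Cc1ccccc1
F13 | step 4 | (4S)-4-benzyl-3-[(2S)-5-methyl-2-(prop-1-en-2-yl)hex-4-enoyl]-1,3-oxazolidin-2-one | C=C(C)[C@H](CC=C(C)C)C(=O)N1C(=O)OC[C@@H]1Cc1ccccc1
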